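**The decision.** If you must choose between stopping at Monday's 2.0 h and paying for Sunday's 3.0 h, ask first whether a difference in excess could be read at all.

| flask | left-handed substrate | right-handed substrate | coupling partner | free catalyst | remark | time |
|---|---|---|---|---|---|---|
| midnight | 0.30 M | 0.30 M | 0.60 M | 3 mM | run made earlier |  |
| winter | 0.30 M | 0.30 M | 0.60 M | 6.8 mM | run made earlier |  |
| dawn | 0.30 M | 0.30 M | 1.2 M | 4.5 mM | run made earlier |  |
| Monday's | 0.30 M | 0.30 M | 0.600 M | 4.5 mM |  | 2.0 h |
| Sunday's | 0.30 M | 0.30 M | 0.600 M | 4.5 mM |  | 3.0 h |

- midnight (time / min: left-handed product / %, right-handed product / %): 6.00: 7.1, 8.1; 20.0: 17.6, 18.1; 30.0: 22.6, 23.7; 50.0: 29.6, 29.9; 80.0: 36.5, 35.1; 90.0: 37.3, 36.9; 120: 38.8, 38.5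
- winter (time / min: left-handed product / %, right-handed product / %): 15.0: 26.0, 27.3; 30.0: 35.7, 35.0; 50.0: 40.4, 39.9; 60.0: 41.7, 42.0; 80.0: 43.3, 44.4; 90.0: 43.8, 44.0; 120: 45.1, 46.1
- dawn (time / min: left-handed product / %, right-handed product / %): 10.0: 27.1, 28.0; 20.0: 40.8, 40.0; 30.0: 45.6, 44.8; 60.0: 49.5, 49.3; 120: 49.0, 49.4

(readings scatter by 0.5 percentage points)

- free catalyst is single-handed; left-handed substrate and right-handed substrate are mirror images of each other, charged as a racemate, each of them at the stated concentration
- an excess is the difference of the two amounts in percent of their sum
- an excess is below zero if the other one leads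

1. which one finishes higher in excess of left-handed product over right-handed product in the product ("neither" within 2 percentage points) (Monday's / Sunday's / neither)
2. excess of left-handed product over right-handed product in the product at the end, Monday's
3. excess of left-handed product over right-handed product in the product at the end, Sunday's

**Excess window.** Write the balance of the coupling partner, taking one coupling partner per product. Then in Monday's and Sunday's c(coupling partner) of 0.600 M against 0.600 M of substrates together caps the two products' sum at 100%. An excess from one pair of readings scatters by the square root of 2 times 0.5 percentage points, divided by that sum. At the cap this excess window is 0.707%, and it widens as the sum shrinks. The first midnight reading shows an excess of −6.58% in a window of 4.65%.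

**My choice.** At the cap, two excesses differ with a scatter of 1.00%, smaller than the margin of 2 points. So I would keep the recipe and run both flasks, with one pair of readings from each.

**The forecast.** It says neither: 0% for Monday's (−1.2% to 1.2%) and 0% for Sunday's (−1.2% to 1.2%), since the catalyst “shows no measurable preference between the mirror-image substrates”.

**The flask.** Monday's gives an excess of 0.0486% and Sunday's 0.0217%, so the answer is neither. Monday's products sum to 84.9%, so its window is 0.833%, larger than its excess. Monday's flask stopped at 30 min holds an excess of −0.109% in a window of 1.19%.

    2 coupling partner → self-condensation product (k = 0.0239 L mol⁻¹ min⁻¹)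
    free catalyst + left-handed substrate ⇌ catalyst intermediate A (K = 1.60 L mol⁻¹, k = 3110 L mol⁻¹ min⁻¹)
    free catalyst + right-handed substrate ⇌ catalyst intermediate B (K = 8.70 L mol⁻¹, k = 1140 L mol⁻¹ min⁻¹)
    left-handed product ⇌ right-handed product (k = 0.359 min⁻¹)
    coupling partner + catalyst intermediate A → free catalyst + left-handed product (k = 44.4 L mol⁻¹ min⁻¹)
    coupling partner + catalyst intermediate B → free catalyst + right-handed product (k = 18.2 L mol⁻¹ min⁻¹)
    coupling partner ⇌ dormant form (K = 0.958, k = 3.30 min⁻¹)

**Fast exchange.** In Monday's at 0.214 h, coupling through catalyst intermediate B uses coupling partner 1.5 times as fast as coupling through catalyst intermediate A, and right-handed product is made 4.91 times faster than it is used up. Through racemisation the difference of the two products halves in 0.965 min, far shorter than Monday's 2.0 h.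

The readings stem from a simulated flask for substances that don't exist; noise was put on by code.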